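Retrosynthetic overview
1. Feature: in the second dihydrobenzofuran (O1', C2' with ring E, C3', ring D), the fusion carbon C3a' lies between the oxygen-bearing carbons C7a' (O1') and C4' (OH) and opposite the styryl-bearing C6'. This is the benzo ring of a 5,7-dioxygenated flavanone whose C4 carbonyl carbon has been moved out of the ring onto C3'. The first dihydrobenzofuran (O1, C2 with ring A, C3 with ring C, ring B, C6 bonded to C3') repeats the pattern.
2. Late disconnections: seven O-benzyl groups; then C3'–C6 (nickel-catalysed decarboxylative arylation of a C3' carboxyl by a ring B aryl metal); then C6'–styryl (Heck) and C3–ring C (decarboxylative arylation).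
3. Key disconnection: C3'–C3a' (and likewise C3–C3a) goes back to the C4–C4a bond of an enantioenriched flavanone. In the forward sense a trivalent-iodine 1,2-aryl shift contracts the pyranone to the dihydrofuran and leaves C4 as a methyl ester handle.
4. Both flavanones come from one 5-benzyloxy-7-triflyloxychromone by enantioselective palladium-catalysed arylboronic acid addition, one ligand enantiomer per half. Ring order: pyranone (bought) → second dihydrofuran → first dihydrofuran → union, after which no ring is formed.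

Key step: step 4

Numbering: unprimed locants belong to the first dihydrobenzofuran (ring A on C2, benzo ring B, ring C on C3). Primed locants belong to the second (benzo ring D, ring E on C2', ring F in the styryl group). Flavanone C2, C3, C4a, C5 and C7 become C2', C3', C3a', C4' and C6'.
Assumption: the sense of induction in steps 3 and 8 is assigned by analogy with the facial preference of t-BuPyOx–palladium catalysts with cyclic enones ((S)-ligand giving the (2R)-flavanone); if the chromone responds in the opposite sense, the two ligand enantiomers change places between steps 3 and 8 and nothing else changes.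

Step 1
Reactants: 1 5,7-dihydroxychromone
Product: 2 5-hydroxy-4-oxo-4H-chromen-7-yl trifluoromethanesulfonate
Conditions: PhNTf2 (1.05 equiv), i-Pr2NEt (1.2 equiv), DMF, 0 °C to rt
Reagents that add atoms: N-phenylbis(trifluoromethanesulfonimide), O=S(=O)(N(c1ccccc1)S(=O)(=O)C(F)(F)F)C(F)(F)F
Why: Chemoselective O-sulfonylation of a phenol: the C7 hydroxyl is the free, more acidic vinylogous acid, whereas the C5 hydroxyl is held in a hydrogen bond to the C4 carbonyl, so one equivalent of the mild triflyl donor should react at O7 only.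

Step 2
Reactants: 2 5-hydroxy-4-oxo-4H-chromen-7-yl trifluoromethanesulfonate
Product: 3 5-(benzyloxy)-4-oxo-4H-chromen-7-yl trifluoromethanesulfonate
Conditions: BnBr (1.3 equiv), K2CO3 (1.5 equiv), DMF, 40 °C
Reagents that add atoms: benzyl bromide, BrCc1ccccc1
Why: Williamson ether synthesis: carbonate in a dipolar aprotic solvent frees the chelated C5 phenoxide for benzylation, and the anhydrous medium spares the aryl triflate and the C2-unsubstituted pyranone.

Step 3
Reactants: 3 5-(benzyloxy)-4-oxo-4H-chromen-7-yl trifluoromethanesulfonate; 4 4-benzyloxyphenylboronic acid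
Product: 5 (2R)-5-(benzyloxy)-2-[4-(benzyloxy)phenyl]-4-oxochroman-7-yl trifluoromethanesulfonate
Conditions: Pd(OCOCF3)2 (5 mol%), (S)-t-BuPyOx (6 mol%), NH4PF6 (30 mol%), H2O (5 equiv), 4 (2 equiv), ClCH2CH2Cl, 60 °C; recrystallisation
Reagents that add atoms: none
Why: Enantioselective conjugate addition of an arylboronic acid to a chromone under cationic divalent palladium/pyridine-oxazoline catalysis: the aryl-palladium species inserts the C2=C3 bond while the tert-butyl group of the ligand shields one face, which sets C2 (the future C2') as (R), water protonates the palladium enolate, and because palladium stays divalent the aryl triflate is left alone.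

Step 4
Reactants: 5 (2R)-5-(benzyloxy)-2-[4-(benzyloxy)phenyl]-4-oxochroman-7-yl trifluoromethanesulfonate
Product: 8 methyl (2R,3R)-4-(benzyloxy)-2-[4-(benzyloxy)phenyl]-6-(triflyloxy)-2,3-dihydrobenzofuran-3-carboxylate, via methyl enol ether 6 (not isolated), via iodane ketal 7 (not isolated)
Conditions: PhI(OAc)2 (1.1 equiv), H2SO4 (0.5 equiv), HC(OMe)3, 0 °C to rt; aq NaHCO3 work-up
Reagents that add atoms: trimethyl orthoformate, COC(OC)OC; water, O
Why: Acid and orthoformate convert the C4 ketone into methyl enol ether 6, PhI(OAc)2 adds to its C3 on the face away from ring E while methanol caps C4, and in the resulting iodane ketal 7 the pseudo-equatorial C3–iodine bond lies antiperiplanar to C4–C4a, so ring D carbon C4a (the future C3a') slides from C4 to C3 through a bridged arenium transition state as iodobenzene departs; the dimethoxycarbenium ion left on the old C4 collapses to the methyl ester on aqueous work-up. The closest known reaction type is the oxidative ring contraction of flavanones to trans methyl 2-aryl-2,3-dihydrobenzofuran-3-carboxylates with PhI(OAc)2 or Tl(NO3)3 in trimethyl orthoformate, itself a cyclic case of the 1,2-aryl shift that turns aryl alkyl ketones into 2-arylalkanoates. The dihydrofuran ring (O1', C2', C3', C3a', C7a') closes by this intramolecular 1,2-shift, a six-to-five contraction that makes the C3'–C3a' bond without any ring bond being formed by an outside nucleophile. C2' is a spectator and keeps its (R) configuration; C3' is controlled by C2', because anti addition of iodine followed by inversion in the shift puts the ester carbon trans to ring E, and the same (2R,3R) isomer is favoured if the acidic C3' centre equilibrates. The step needs ring D to migrate in preference to a shift of ring E from C2 to C3 and to loss of the C2 proton together with iodobenzene. The two methoxy groups on C4 push the C4–C4a bond, O1 and the C5 benzyloxy group ortho to C4a stabilise the bridged cation enough to outweigh the para triflate, and the diequatorial placement of ring E and iodine keeps the C2–aryl bond out of alignment with the leaving group.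

Step 5
Reactants: 8 methyl (2R,3R)-4-(benzyloxy)-2-[4-(benzyloxy)phenyl]-6-(triflyloxy)-2,3-dihydrobenzofuran-3-carboxylate; 9 4-benzyloxystyrene
Product: 10 methyl (2R,3R)-4-(benzyloxy)-2-[4-(benzyloxy)phenyl]-6-[(E)-4-(benzyloxy)styryl]-2,3-dihydrobenzofuran-3-carboxylate
Conditions: Pd(OAc)2 (5 mol%), PPh3 (12 mol%), LiCl (3 equiv), Et3N (2 equiv), DMF, 90 °C
Reagents that add atoms: none
Why: Heck reaction of an aryl triflate: chloride converts the cationic aryl-palladium triflate into a neutral aryl-palladium chloride so that the electron-rich styrene is arylated at its terminal carbon, syn insertion and syn β-hydride elimination give the (E)-stilbene, and the amine base is too weak to open or epimerise the trans ester.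

Step 6
Reactants: 10 methyl (2R,3R)-4-(benzyloxy)-2-[4-(benzyloxy)phenyl]-6-[(E)-4-(benzyloxy)styryl]-2,3-dihydrobenzofuran-3-carboxylate
Product: 11 (2R,3R)-4-(benzyloxy)-2-[4-(benzyloxy)phenyl]-6-[(E)-4-(benzyloxy)styryl]-2,3-dihydrobenzofuran-3-carboxylic acid
Conditions: Me3SnOH (6 equiv), ClCH2CH2Cl, 80 °C; 5% aq HCl wash
Reagents that add atoms: trimethyltin hydroxide, C[Sn](C)(C)O
Why: Ester cleavage with Me3SnOH, a near-neutral hydroxide donor, which avoids the C3' enolate and therefore the E1cB opening of the O1'–C2' bond that would erase the C2' centre.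

Step 7
Reactants: 11 (2R,3R)-4-(benzyloxy)-2-[4-(benzyloxy)phenyl]-6-[(E)-4-(benzyloxy)styryl]-2,3-dihydrobenzofuran-3-carboxylic acid
Product: 12 1,3-dioxoisoindolin-2-yl (2R,3R)-4-(benzyloxy)-2-[4-(benzyloxy)phenyl]-6-[(E)-4-(benzyloxy)styryl]-2,3-dihydrobenzofuran-3-carboxylate
Conditions: N-hydroxyphthalimide (1.1 equiv), DIC (1.1 equiv), DMAP (0.1 equiv), CH2Cl2, 0 °C to rt
Reagents that add atoms: N-hydroxyphthalimide, O=C1c2ccccc2C(=O)N1O
Why: Carbodiimide (Steglich-type) esterification gives the redox-active ester under almost base-free conditions, so C2' is not endangered and the C3' centre, which is erased in step 15 anyway, need not be guarded.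

Step 8
Reactants: 3 5-(benzyloxy)-4-oxo-4H-chromen-7-yl trifluoromethanesulfonate; 13 4-benzyloxy-3-methoxyphenylboronic acid
Product: 14 (2S)-5-(benzyloxy)-2-[4-(benzyloxy)-3-methoxyphenyl]-4-oxochroman-7-yl trifluoromethanesulfonate
Conditions: Pd(OCOCF3)2 (5 mol%), (R)-t-BuPyOx (6 mol%), NH4PF6 (30 mol%), H2O (5 equiv), 13 (2 equiv), ClCH2CH2Cl, 60 °C; recrystallisation
Reagents that add atoms: none
Why: The same enantioselective palladium-catalysed conjugate addition as in step 3, run with the mirror-image ligand so that the aryl group reaches the opposite face of the chromone and C2 is set as (S).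

Step 9
Reactants: 14 (2S)-5-(benzyloxy)-2-[4-(benzyloxy)-3-methoxyphenyl]-4-oxochroman-7-yl trifluoromethanesulfonate
Product: 17 methyl (2S,3S)-4-(benzyloxy)-2-[4-(benzyloxy)-3-methoxyphenyl]-6-(triflyloxy)-2,3-dihydrobenzofuran-3-carboxylate, via methyl enol ether 15 (not isolated), via iodane ketal 16 (not isolated)
Conditions: PhI(OAc)2 (1.1 equiv), H2SO4 (0.5 equiv), HC(OMe)3, 0 °C to rt; aq NaHCO3 work-up
Reagents that add atoms: trimethyl orthoformate, COC(OC)OC; water, O
Why: Trivalent-iodine oxidative ring contraction of a flavanone as in step 4, in the mirror-image series: ring B carbon C4a shifts from C4 to C3 and closes the first dihydrofuran ring, C2 stays (S), and anti iodination followed by inversion places the ester trans to ring A, setting C3 as (S).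

Step 10
Reactants: 17 methyl (2S,3S)-4-(benzyloxy)-2-[4-(benzyloxy)-3-methoxyphenyl]-6-(triflyloxy)-2,3-dihydrobenzofuran-3-carboxylate
Product: 18 (2S,3S)-4-(benzyloxy)-2-[4-(benzyloxy)-3-methoxyphenyl]-6-(triflyloxy)-2,3-dihydrobenzofuran-3-carboxylic acid
Conditions: Me3SnOH (6 equiv), ClCH2CH2Cl, 80 °C; 5% aq HCl wash
Reagents that add atoms: trimethyltin hydroxide, C[Sn](C)(C)O
Why: The same near-neutral Me3SnOH ester cleavage as in step 6, chosen here also because it should spare the aryl triflate, which aqueous hydroxide would hydrolyse.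

Step 11
Reactants: 18 (2S,3S)-4-(benzyloxy)-2-[4-(benzyloxy)-3-methoxyphenyl]-6-(triflyloxy)-2,3-dihydrobenzofuran-3-carboxylic acid
Product: 19 1,3-dioxoisoindolin-2-yl (2S,3S)-4-(benzyloxy)-2-[4-(benzyloxy)-3-methoxyphenyl]-6-(triflyloxy)-2,3-dihydrobenzofuran-3-carboxylate
Conditions: N-hydroxyphthalimide (1.1 equiv), DIC (1.1 equiv), DMAP (0.1 equiv), CH2Cl2, 0 °C to rt
Reagents that add atoms: N-hydroxyphthalimide, O=C1c2ccccc2C(=O)N1O
Why: Carbodiimide (Steglich-type) esterification to the redox-active ester, as in step 7, with no reagent present that attacks the triflate or C2.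

Step 12
Reactants: 20 5-iodoresorcinol
Product: 21 1,3-bis(benzyloxy)-5-iodobenzene
Conditions: BnBr (2.3 equiv), K2CO3 (2.5 equiv), DMF, rt to 50 °C
Reagents that add atoms: benzyl bromide, BrCc1ccccc1
Why: Double Williamson ether synthesis on a symmetrical resorcinol, in which the aryl iodide is inert.

Step 13
Reactants: 19 1,3-dioxoisoindolin-2-yl (2S,3S)-4-(benzyloxy)-2-[4-(benzyloxy)-3-methoxyphenyl]-6-(triflyloxy)-2,3-dihydrobenzofuran-3-carboxylate; 21 1,3-bis(benzyloxy)-5-iodobenzene
Product: 22 (2S,3S)-4-(benzyloxy)-2-[4-(benzyloxy)-3-methoxyphenyl]-3-[3,5-bis(benzyloxy)phenyl]-2,3-dihydrobenzofuran-6-yl trifluoromethanesulfonate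
Conditions: 21 (1.5 equiv), NiCl2(dme) (10 mol%), 4,4'-di-tert-butyl-2,2'-bipyridine (10 mol%), Zn dust (2 equiv), DMA, 25 °C
Reagents that add atoms: none
Why: Nickel-catalysed decarboxylative cross-electrophile coupling of an N-hydroxyphthalimide ester with an aryl iodide: bipyridine-bound zerovalent nickel inserts into the C–I bond of 21 far faster than into the C6 triflate, single-electron reduction of 19 releases CO2 and the planar benzylic C3 radical, and the aryl-nickel species captures it on the face away from ring A, so reductive elimination resets C3 as (S), trans to the untouched C2.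

Step 14
Reactants: 22 (2S,3S)-4-(benzyloxy)-2-[4-(benzyloxy)-3-methoxyphenyl]-3-[3,5-bis(benzyloxy)phenyl]-2,3-dihydrobenzofuran-6-yl trifluoromethanesulfonate
Product: 23 (2S,3S)-4-(benzyloxy)-2-[4-(benzyloxy)-3-methoxyphenyl]-3-[3,5-bis(benzyloxy)phenyl]-6-bromo-2,3-dihydrobenzofuran
Conditions: Pd2(dba)3 (2.5 mol%), t-BuBrettPhos (7.5 mol%), KBr (2 equiv), KF (0.5 equiv), 1,4-dioxane, 130 °C, sealed tube
Reagents that add atoms: potassium bromide, [K+].[Br-]
Why: Palladium-catalysed triflate-to-bromide exchange: zerovalent palladium carrying the very bulky biaryl phosphine inserts into the unhindered C6–OTf bond, bromide replaces triflate on the metal, and the ligand bulk forces C–Br reductive elimination, while the all-ether substrate has no group that suffers at this temperature and C2 and C3 are not involved.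

Step 15
Reactants: 23 (2S,3S)-4-(benzyloxy)-2-[4-(benzyloxy)-3-methoxyphenyl]-3-[3,5-bis(benzyloxy)phenyl]-6-bromo-2,3-dihydrobenzofuran; 12 1,3-dioxoisoindolin-2-yl (2R,3R)-4-(benzyloxy)-2-[4-(benzyloxy)phenyl]-6-[(E)-4-(benzyloxy)styryl]-2,3-dihydrobenzofuran-3-carboxylate
Product: 26 hepta-O-benzyl gnetin K, (2S,3S,2'R,3'R), via aryllithium 24 (not isolated), via arylzinc chloride 25 (not isolated)
Conditions: 23 (1.5 equiv), n-BuLi (1.5 equiv), THF, −78 °C; ZnCl2 (1.6 equiv), −78 °C to rt; then 12 (1.0 equiv), NiCl2(dme) (20 mol%), 4,4'-di-tert-butyl-2,2'-bipyridine (40 mol%), THF/DMF, 25 °C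
Reagents that add atoms: none
Why: Bromine–lithium exchange and transmetalation give arylzinc 25 for a nickel-catalysed decarboxylative Negishi-type arylation of the redox-active ester: the aryl-nickel species reduces 12, CO2 is lost, and the planar C3' radical is captured anti to ring E by the unhindered ring B aryl, which forms C3'–C6 and sets C3' as (R), trans to the untouched C2', while pairs containing a minor fragment enantiomer become separable diastereomers.

Step 16
Reactants: 26 hepta-O-benzyl gnetin K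
Product: 27 gnetin K
Conditions: BCl3 (1 M in CH2Cl2, 16 equiv), pentamethylbenzene (25 equiv), CH2Cl2, −78 °C; then H2O
Reagents that add atoms: none
Why: Lewis-acid debenzylation with a non-basic cation scavenger: BCl3 ionises the seven aryl benzyl ethers at −78 °C and pentamethylbenzene removes the benzyl cations by Friedel–Crafts alkylation, conditions that should leave the stilbene double bond (which rules out hydrogenolysis), the ring A methyl ether and the four stereocentres untouched.

Compound list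
1 | 5,7-dihydroxychromone | O=c1ccoc2cc(O)cc(O)c12 | starting material
2 | 5-hydroxy-4-oxo-4H-chromen-7-yl trifluoromethanesulfonate | O=c1ccoc2cc(OS(=O)(=O)C(F)(F)F)cc(O)c12 | intermediate
3 | 5-(benzyloxy)-4-oxo-4H-chromen-7-yl trifluoromethanesulfonate | O=c1ccoc2cc(OS(=O)(=O)C(F)(F)F)cc(OCc3ccccc3)c12 | intermediate
4 | 4-benzyloxyphenylboronic acid | OB(O)c1ccc(OCc2ccccc2)cc1 | starting material
5 | (2R)-5-(benzyloxy)-2-[4-(benzyloxy)phenyl]-4-oxochroman-7-yl trifluoromethanesulfonate | O=C1C[C@H](c2ccc(OCc3ccccc3)cc2)Oc2cc(OS(=O)(=O)C(F)(F)F)cc(OCc3ccccc3)c12 | intermediate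
6 | (2R)-5-(benzyloxy)-2-[4-(benzyloxy)phenyl]-4-methoxy-2H-chromen-7-yl trifluoromethanesulfonate (methyl enol ether, not isolated) | COC1=C[C@H](c2ccc(OCc3ccccc3)cc2)Oc2cc(OS(=O)(=O)C(F)(F)F)cc(OCc3ccccc3)c12 | intermediate
7 | (2S,3S)-3-[acetoxy(phenyl)iodanyl]-5-(benzyloxy)-2-[4-(benzyloxy)phenyl]-4,4-dimethoxychroman-7-yl trifluoromethanesulfonate (iodine trans to ring E; C2 spatially as in 5, descriptor changed by the iodine on C3; not isolated) | COC1(OC)[C@@H](I(OC(C)=O)c2ccccc2)[C@H](c2ccc(OCc3ccccc3)cc2)Oc2cc(OS(=O)(=O)C(F)(F)F)cc(OCc3ccccc3)c12 | intermediate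
8 | methyl (2R,3R)-4-(benzyloxy)-2-[4-(benzyloxy)phenyl]-6-(triflyloxy)-2,3-dihydrobenzofuran-3-carboxylate (trans) | COC(=O)[C@@H]1c2c(OCc3ccccc3)cc(OS(=O)(=O)C(F)(F)F)cc2O[C@H]1c1ccc(OCc2ccccc2)cc1 | intermediate
9 | 4-benzyloxystyrene | C=Cc1ccc(OCc2ccccc2)cc1 | starting material
10 | methyl (2R,3R)-4-(benzyloxy)-2-[4-(benzyloxy)phenyl]-6-[(E)-4-(benzyloxy)styryl]-2,3-dihydrobenzofuran-3-carboxylate | COC(=O)[C@@H]1c2c(OCc3ccccc3)cc(/C=C/c3ccc(OCc4ccccc4)cc3)cc2O[C@H]1c1ccc(OCc2ccccc2)cc1 | intermediate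
11 | (2R,3R)-4-(benzyloxy)-2-[4-(benzyloxy)phenyl]-6-[(E)-4-(benzyloxy)styryl]-2,3-dihydrobenzofuran-3-carboxylic acid | OC(=O)[C@@H]1c2c(OCc3ccccc3)cc(/C=C/c3ccc(OCc4ccccc4)cc3)cc2O[C@H]1c1ccc(OCc2ccccc2)cc1 | intermediate
12 | 1,3-dioxoisoindolin-2-yl (2R,3R)-4-(benzyloxy)-2-[4-(benzyloxy)phenyl]-6-[(E)-4-(benzyloxy)styryl]-2,3-dihydrobenzofuran-3-carboxylate | O=C(ON1C(=O)c2ccccc2C1=O)[C@@H]1c2c(OCc3ccccc3)cc(/C=C/c3ccc(OCc4ccccc4)cc3)cc2O[C@H]1c1ccc(OCc2ccccc2)cc1 | intermediate
13 | 4-benzyloxy-3-methoxyphenylboronic acid | COc1cc(B(O)O)ccc1OCc1ccccc1 | starting material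
14 | (2S)-5-(benzyloxy)-2-[4-(benzyloxy)-3-methoxyphenyl]-4-oxochroman-7-yl trifluoromethanesulfonate | O=C1C[C@@H](c2ccc(OCc3ccccc3)c(OC)c2)Oc2cc(OS(=O)(=O)C(F)(F)F)cc(OCc3ccccc3)c12 | intermediate
15 | (2S)-5-(benzyloxy)-2-[4-(benzyloxy)-3-methoxyphenyl]-4-methoxy-2H-chromen-7-yl trifluoromethanesulfonate (methyl enol ether, not isolated) | COC1=C[C@@H](c2ccc(OCc3ccccc3)c(OC)c2)Oc2cc(OS(=O)(=O)C(F)(F)F)cc(OCc3ccccc3)c12 | intermediate
16 | (2R,3R)-3-[acetoxy(phenyl)iodanyl]-5-(benzyloxy)-2-[4-(benzyloxy)-3-methoxyphenyl]-4,4-dimethoxychroman-7-yl trifluoromethanesulfonate (iodine trans to ring A; C2 spatially as in 14; not isolated) | COC1(OC)[C@H](I(OC(C)=O)c2ccccc2)[C@@H](c2ccc(OCc3ccccc3)c(OC)c2)Oc2cc(OS(=O)(=O)C(F)(F)F)cc(OCc3ccccc3)c12 | intermediate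
17 | methyl (2S,3S)-4-(benzyloxy)-2-[4-(benzyloxy)-3-methoxyphenyl]-6-(triflyloxy)-2,3-dihydrobenzofuran-3-carboxylate (trans) | COC(=O)[C@H]1c2c(OCc3ccccc3)cc(OS(=O)(=O)C(F)(F)F)cc2O[C@@H]1c1ccc(OCc2ccccc2)c(OC)c1 | intermediate
18 | (2S,3S)-4-(benzyloxy)-2-[4-(benzyloxy)-3-methoxyphenyl]-6-(triflyloxy)-2,3-dihydrobenzofuran-3-carboxylic acid | OC(=O)[C@H]1c2c(OCc3ccccc3)cc(OS(=O)(=O)C(F)(F)F)cc2O[C@@H]1c1ccc(OCc2ccccc2)c(OC)c1 | intermediate
19 | 1,3-dioxoisoindolin-2-yl (2S,3S)-4-(benzyloxy)-2-[4-(benzyloxy)-3-methoxyphenyl]-6-(triflyloxy)-2,3-dihydrobenzofuran-3-carboxylate | O=C(ON1C(=O)c2ccccc2C1=O)[C@H]1c2c(OCc3ccccc3)cc(OS(=O)(=O)C(F)(F)F)cc2O[C@@H]1c1ccc(OCc2ccccc2)c(OC)c1 | intermediate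
20 | 5-iodoresorcinol (5-iodobenzene-1,3-diol) | Oc1cc(O)cc(I)c1 | starting material
21 | 1,3-bis(benzyloxy)-5-iodobenzene | Ic1cc(OCc2ccccc2)cc(OCc2ccccc2)c1 | intermediate
22 | (2S,3S)-4-(benzyloxy)-2-[4-(benzyloxy)-3-methoxyphenyl]-3-[3,5-bis(benzyloxy)phenyl]-2,3-dihydrobenzofuran-6-yl trifluoromethanesulfonate (trans) | COc1cc([C@H]2Oc3cc(OS(=O)(=O)C(F)(F)F)cc(OCc4ccccc4)c3[C@@H]2c2cc(OCc3ccccc3)cc(OCc3ccccc3)c2)ccc1OCc1ccccc1 | intermediate
23 | (2S,3S)-4-(benzyloxy)-2-[4-(benzyloxy)-3-methoxyphenyl]-3-[3,5-bis(benzyloxy)phenyl]-6-bromo-2,3-dihydrobenzofuran | COc1cc([C@H]2Oc3cc(Br)cc(OCc4ccccc4)c3[C@@H]2c2cc(OCc3ccccc3)cc(OCc3ccccc3)c2)ccc1OCc1ccccc1 | intermediate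
24 | C6 aryllithium derived from 23 (not isolated) | COc1cc([C@H]2Oc3cc([Li])cc(OCc4ccccc4)c3[C@@H]2c2cc(OCc3ccccc3)cc(OCc3ccccc3)c2)ccc1OCc1ccccc1 | intermediate
25 | C6 arylzinc chloride derived from 24 (not isolated) | COc1cc([C@H]2Oc3cc([Zn]Cl)cc(OCc4ccccc4)c3[C@@H]2c2cc(OCc3ccccc3)cc(OCc3ccccc3)c2)ccc1OCc1ccccc1 | intermediate
26 | hepta-O-benzyl gnetin K: (2S,3S)-4-(benzyloxy)-2-[4-(benzyloxy)-3-methoxyphenyl]-3-[3,5-bis(benzyloxy)phenyl]-6-{(2R,3R)-4-(benzyloxy)-2-[4-(benzyloxy)phenyl]-6-[(E)-4-(benzyloxy)styryl]-2,3-dihydrobenzofuran-3-yl}-2,3-dihydrobenzofuran | COc1cc([C@H]2Oc3cc([C@@H]4c5c(OCc6ccccc6)cc(/C=C/c6ccc(OCc7ccccc7)cc6)cc5O[C@H]4c4ccc(OCc5ccccc5)cc4)cc(OCc4ccccc4)c3[C@@H]2c2cc(OCc3ccccc3)cc(OCc3ccccc3)c2)ccc1OCc1ccccc1 | intermediate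
27 | gnetin K, (2S,3S,2'R,3'R), (E)-alkene | COc1cc([C@H]2Oc3cc([C@@H]4c5c(O)cc(/C=C/c6ccc(O)cc6)cc5O[C@H]4c4ccc(O)cc4)cc(O)c3[C@@H]2c2cc(O)cc(O)c2)ccc1O | target

Total step count: 16
Longest linear sequence: 10 steps (1, 2, 8, 9, 10, 11, 13, 14, 15, 16)

Steps most likely to fail

Step 4 (key step). Four processes threaten it:
- Enol ether formation may be slow next to the peri C5 benzyloxy group.
- Ring E may shift from C2 to C3 instead of ring D from C4 to C3.
- The C2–C3 bond may simply be dehydrogenated.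
- The acid may open the O1–C2 bond and erode enantiopurity.

The fallback sets out from 5 and comes back at 8. It keeps the same 1,2-shift of the ring D carbon but drives it through a carbene and ketene instead of an iodane. The lithium enolate of 5 (LiHMDS, THF, −78 °C) is acylated with CF3CO2CH2CF3 to the 3-trifluoroacetyl flavanone F1. Detrifluoroacetylative Regitz diazo transfer (MsN3, Et3N, H2O, MeCN, rt) gives the 3-diazoflavanone F2. Irradiation (300 nm, MeOH/THF, 0 °C) triggers a photochemical Wolff rearrangement. The cyclic diazoketone is locked s-cis, so loss of nitrogen and migration of C4a from C4 to C3 should be concerted and give the ketene F3. Methanol adds to the ketene, and protonation anti to ring E should deliver mainly the cis ester F4. DBU in CH2Cl2 then equilibrates this to the trans ester 8.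

Step 15. The arylzinc may be protonated or homocoupled. The hindered benzylic C3' radical may dimerise or abstract hydrogen before nickel captures it. An excess of the precious ring B fragment is also consumed.

The fallback sets out from 23 and comes back at 26. It replaces the organometallic nucleophile with a cross-electrophile manifold. An aromatic Finkelstein reaction (CuI, NaI, trans-N,N'-dimethylcyclohexane-1,2-diamine, dioxane, 110 °C) converts 23 into the aryl iodide F5. This iodide is coupled with 12 under the reductive conditions of step 13 (NiCl2(dme), 4,4'-di-tert-butyl-2,2'-bipyridine, Zn dust, DMA, 25 °C, slow addition of 12). No strong base or preformed organometallic is then needed, and unreacted iodide can be recovered.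

Step 14. C–Br reductive elimination from palladium may be slow. Fluoride and adventitious water may cleave the S–O bond of the triflate. The aryl-palladium species may be reduced at 130 °C.

The fallback sets out from 22 and comes back at 23, and it passes through boron at lower temperature. Miyaura borylation (PdCl2(dppf), B2pin2, KOAc, dioxane, 80 °C) gives the C6 pinacol boronate F6. Copper-mediated bromodeboronation (CuBr2, MeOH/H2O, 80 °C) then returns bromide 23.

Further compounds
F1 | step 4 | (2R)-5-(benzyloxy)-2-[4-(benzyloxy)phenyl]-4-oxo-3-(trifluoroacetyl)chroman-7-yl trifluoromethanesulfonate (C3 epimers and enol form) | O=C1C(C(=O)C(F)(F)F)[C@H](c2ccc(OCc3ccccc3)cc2)Oc2cc(OS(=O)(=O)C(F)(F)F)cc(OCc3ccccc3)c12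
F2 | step 4 | 5-(benzyloxy)-2-[4-(benzyloxy)phenyl]-3-diazo-4-oxochroman-7-yl trifluoromethanesulfonate, C2 spatially as in 5 (descriptor 2S) | O=C1C(=[N+]=[N-])[C@H](c2ccc(OCc3ccccc3)cc2)Oc2cc(OS(=O)(=O)C(F)(F)F)cc(OCc3ccccc3)c12
F3 | step 4 | 4-(benzyloxy)-2-[4-(benzyloxy)phenyl]-3-(oxomethylidene)-2,3-dihydrobenzofuran-6-yl trifluoromethanesulfonate (ketene, C2 spatially as in 5) | O=C=C1c2c(OCc3ccccc3)cc(OS(=O)(=O)C(F)(F)F)cc2O[C@H]1c1ccc(OCc2ccccc2)cc1
F4 | step 4 | methyl (2R,3S)-4-(benzyloxy)-2-[4-(benzyloxy)phenyl]-6-(triflyloxy)-2,3-dihydrobenzofuran-3-carboxylate (cis) | COC(=O)[C@H]1c2c(OCc3ccccc3)cc(OS(=O)(=O)C(F)(F)F)cc2O[C@H]1c1ccc(OCc2ccccc2)cc1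
F5 | step 15 | (2S,3S)-4-(benzyloxy)-2-[4-(benzyloxy)-3-methoxyphenyl]-3-[3,5-bis(benzyloxy)phenyl]-6-iodo-2,3-dihydrobenzofuran | COc1cc([C@H]2Oc3cc(I)cc(OCc4ccccc4)c3[C@@H]2c2cc(OCc3ccccc3)cc(OCc3ccccc3)c2)ccc1OCc1ccccc1
F6 | step 14 | (2S,3S)-4-(benzyloxy)-2-[4-(benzyloxy)-3-methoxyphenyl]-3-[3,5-bis(benzyloxy)phenyl]-6-(4,4,5,5-tetramethyl-1,3,2-dioxaborolan-2-yl)-2,3-dihydrobenzofuran | COc1cc([C@H]2Oc3cc(B4OC(C)(C)C(C)(C)O4)cc(OCc4ccccc4)c3[C@@H]2c2cc(OCc3ccccc3)cc(OCc3ccccc3)c2)ccc1OCc1ccccc1
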